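**Retrosynthetic overview**

1. The strategy rests on the fully substituted quinone ring (C1–C4, C4a, C8a). Its C2 methyl and C3 E‑allylic C40 chain are the two ends of a 2‑alkyne, so this ring is closed by carbene–alkyne–CO benzannulation (new bonds C1–C2, C3–C4, C4–C4a) on a phenyl group that becomes the benzo ring; the resulting 4‑methoxy‑1‑naphthol is then oxidised to the quinone.
2. The 2‑alkyne is cut at C1′ into an E‑allylic bromide and propynylmagnesium bromide. The E‑C2′=C3′ unit comes from Cp2ZrCl2‑catalysed methylalumination of a terminal alkyne with formaldehyde capture, and that alkyne from a C5′ iodide and a propargyl anion equivalent.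
3. The C16′–C17′ bond is cut into a saturated C5′–C16′ Grignard reagent carrying the C7′/C11′/C15′ stereotriad and a C20 allylic chloride (C17′–C32′).
4. Both pieces come from one ω‑hydroxylated farnesyl silyl ether: threefold asymmetric hydrogenation sets the stereotriad, and a Li2CuCl4‑catalysed isopentyl coupling at C28′ adds the saturated terminal isoprene unit, which farnesol itself lacks.
5. Ring order: the benzo ring is bought with phenyllithium; the only ring made is the oxygenated carbocycle, in the penultimate step.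

Key step: step 17

Assumption: side‑chain atoms are labelled C1′–C32′ from the quinone outwards (target = 7′S,11′R,15′R, all E); in step 3 the ligand enantiomer is taken to be the one that reduces (2E,6E)‑farnesol to (3S,7S)‑3,7,11‑trimethyldodecan‑1‑ol, which is the facial sense needed here.

**Route**

Step 1
Reactants: 1 (2E,6E)-farnesol; 2 tert-butyl(chloro)diphenylsilane
Product: 3 tert-butyl(diphenyl){[(2E,6E)-3,7,11-trimethyldodeca-2,6,10-trien-1-yl]oxy}silane
Conditions: imidazole, DMF, 0 → 23 °C
Reagents that add atoms: tert-butyl(chloro)diphenylsilane (2), CC(C)(C)[Si](Cl)(c1ccccc1)c1ccccc1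
Why: Imidazole‑assisted silylation of a primary allylic alcohol; the TBDPS ether is chosen because it should survive SeO2, the cationic iridium hydrogenation catalyst of step 3, Grignard formation and the Li2CuCl4‑catalysed couplings.

Step 2
Reactants: 3 farnesyl silyl ether
Product: 4 (2E,6E,10E)-12-[(tert-butyldiphenylsilyl)oxy]-2,6,10-trimethyldodeca-2,6,10-trien-1-ol
Conditions: SeO2 (0.2 equiv), t-BuOOH (70% aq., 3 equiv), salicylic acid (0.1 equiv), CH2Cl2, 0 → 23 °C, stopped at partial conversion, 3 recycled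
Reagents that add atoms: tert-butyl hydroperoxide, CC(C)(C)OO (oxygen relayed by catalytic selenium dioxide, O=[Se]=O)
Why: Catalytic SeO2 allylic oxidation (ene reaction, then [2,3]-sigmatropic shift) should attack the terminal, most electron‑rich and least hindered olefin at its E‑methyl group, the C2=C3 olefin being deactivated by the allylic silyloxy group, so the E primary allylic alcohol is expected.

Step 3
Reactants: 4 ω‑hydroxy farnesyl silyl ether
Product: 5 (2R,6R,10S)-12-[(tert-butyldiphenylsilyl)oxy]-2,6,10-trimethyldodecan-1-ol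
Conditions: H2 (50 bar), [Ir(cod)(L)][B(C6H3-3,5-(CF3)2)4] (1 mol%; L = 2-phenyl-7-[(di-o-tolylphosphanyl)oxy]-6,7-dihydro-5H-cyclopenta[b]pyridine, one enantiomer, see assumption), CH2Cl2, 23 °C
Reagents that add atoms: none
Why: Asymmetric hydrogenation of trisubstituted olefins with a cationic iridium complex of a chiral pyridyl phosphinite ligand: the three E olefins share the same local geometry, so one catalyst should add H2 to the homologous face of each and create C2, C6 and C10 (C15′, C11′, C7′) in the same spatial sense under catalyst control.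

Step 4
Reactants: 5 saturated alcohol
Product: 6 {[(3S,7R,11R)-12-bromo-3,7,11-trimethyldodecyl]oxy}(tert-butyl)diphenylsilane
Conditions: CBr4, PPh3, CH2Cl2, 0 °C
Reagents that add atoms: carbon tetrabromide, BrC(Br)(Br)Br
Why: Appel bromination of a primary alcohol by SN2 displacement of the alkoxyphosphonium; the neighbouring C11 stereocentre is not involved.

Step 5
Reactants: 4 ω‑hydroxy farnesyl silyl ether
Product: 7 {[(2E,6E,10E)-12-bromo-3,7,11-trimethyldodeca-2,6,10-trien-1-yl]oxy}(tert-butyl)diphenylsilane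
Conditions: CBr4, PPh3, CH2Cl2, −20 → 0 °C, used at once
Reagents that add atoms: carbon tetrabromide, BrC(Br)(Br)Br
Why: Appel bromination under neutral conditions should convert the primary allylic alcohol into the bromide without allylic transposition or loss of the silyl ether.

Step 6
Reactants: 7 allylic bromide; 8 isopentylmagnesium bromide (i-C5H11MgBr)
Product: 9 tert-butyl(diphenyl){[(2E,6E,10E)-3,7,11,15-tetramethylhexadeca-2,6,10-trien-1-yl]oxy}silane
Conditions: Li2CuCl4 (3 mol%), THF, −78 → −20 °C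
Reagents that add atoms: isopentylmagnesium bromide (8), CC(C)CC[Mg]Br
Why: Grignard allylic substitution catalysed by Li2CuCl4 in THF favours direct α (SN2) displacement at the primary allylic carbon, which should keep the E olefin and install the saturated terminal isoprene unit (C29′–C32′).

Step 7
Reactants: 9 C20 silyl ether
Product: 10 (2E,6E,10E)-3,7,11,15-tetramethylhexadeca-2,6,10-trien-1-ol
Conditions: Bu4NF, THF, 23 °C
Reagents that add atoms: none
Why: Fluoride‑induced cleavage of the Si–O bond, driven by the strong Si–F bond, leaves the three olefins untouched.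

Step 8
Reactants: 10 C20 trienol
Product: 11 (2E,6E,10E)-1-chloro-3,7,11,15-tetramethylhexadeca-2,6,10-triene
Conditions: CH3SO2Cl, LiCl, 2,4,6-collidine, DMF, 0 °C
Reagents that add atoms: lithium chloride (LiCl), [Li+].[Cl-]
Why: Mesylation in the presence of LiCl gives the primary allylic chloride by in‑situ SN2 displacement, a standard way to prenyl‑type chlorides without allylic rearrangement.

Step 9
Reactants: 6 saturated bromide; 11 C20 allylic chloride
Product: 13 tert-butyl(diphenyl){[(3S,7S,11R,14E,18E,22E)-3,7,11,15,19,23,27-heptamethyloctacosa-14,18,22-trien-1-yl]oxy}silane, via Grignard reagent 12 (not isolated)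
Conditions: 6, Mg (activated with BrCH2CH2Br), THF, 45 °C; then 11, Li2CuCl4 (5 mol%), THF, −78 → 0 °C
Reagents that add atoms: none
Why: Grignard formation followed by Li2CuCl4‑catalysed allylic substitution should join C16′ to C17′ by α attack with retention of the E‑C18′=C19′ olefin; the stereocentre β to magnesium is not metalated and keeps its configuration (the descriptor at C7 changes only through priorities).

Step 10
Reactants: 13 C32 silyl ether
Product: 14 (3S,7S,11R,14E,18E,22E)-3,7,11,15,19,23,27-heptamethyloctacosa-14,18,22-trien-1-ol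
Conditions: Bu4NF, THF, 23 °C
Reagents that add atoms: none
Why: Fluoride desilylation releases the C5′ primary alcohol under conditions that do not affect the olefins or stereocentres.

Step 11
Reactants: 14 C32 alcohol
Product: 15 (6E,10E,14E,18R,22S,26S)-28-iodo-2,6,10,14,18,22,26-heptamethyloctacosa-6,10,14-triene
Conditions: I2, PPh3, imidazole, CH2Cl2, 0 → 23 °C
Reagents that add atoms: iodine, II
Why: Appel‑type iodination of the primary alcohol by SN2 displacement of the alkoxyphosphonium under neutral conditions.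

Step 12
Reactants: 15 C32 iodide; 16 1-(trimethylsilyl)propyne
Product: 19 (6S,10R,14R,17E,21E,25E)-6,10,14,18,22,26,30-heptamethylhentriaconta-17,21,25-trien-1-yne, via lithiated 1-(trimethylsilyl)propyne 17 (not isolated), via trimethylsilyl alkyne 18 (not isolated)
Conditions: 16, n-BuLi, THF, −78 → −20 °C; then 15, THF–DMPU, −78 → 23 °C; then K2CO3, MeOH, 23 °C
Reagents that add atoms: 1-(trimethylsilyl)propyne (16), CC#C[Si](C)(C)C
Why: Alkylation of the silyl‑blocked propargyl anion equivalent by the unhindered primary iodide adds C4′–C2′ at the propargylic carbon (the silyl group suppresses allene formation), and methanolysis removes the silyl group to give the terminal alkyne.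

Step 13
Reactants: 19 terminal alkyne; 20 trimethylaluminium (AlMe3); 21 paraformaldehyde
Product: 24 (2E,7S,11R,15R,18E,22E,26E)-3,7,11,15,19,23,27,31-octamethyldotriaconta-2,18,22,26-tetraen-1-ol, via alkenyl(dimethyl)alane 22 (not isolated), via lithium alkenylaluminate 23 (not isolated)
Conditions: AlMe3 (2.5 equiv), Cp2ZrCl2 (0.25 equiv), CH2Cl2, 0 → 23 °C; volatiles removed; n-BuLi, THF, −78 °C; (CH2O)n, −78 → 23 °C; aq. HCl, 0 °C
Reagents that add atoms: trimethylaluminium (20), C[Al](C)C; paraformaldehyde (21), C=O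
Why: Negishi carboalumination adds Me–Al syn across the terminal alkyne (methyl to C3′, aluminium to C2′), and the derived aluminate attacks formaldehyde with retention, so the 2E allylic alcohol follows from the syn addition while the remote trisubstituted olefins are inert.

Step 14
Reactants: 24 C40 allylic alcohol
Product: 25 (2E,7S,11R,15R,18E,22E,26E)-1-bromo-3,7,11,15,19,23,27,31-octamethyldotriaconta-2,18,22,26-tetraene
Conditions: PBr3 (0.4 equiv), pyridine (cat.), Et2O, −10 °C, used at once
Reagents that add atoms: phosphorus tribromide, BrP(Br)Br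
Why: PBr3 converts the primary allylic alcohol into the bromide through its phosphite ester at low temperature, the usual preparation of polyprenyl bromides, and should not transpose or isomerise the olefin.

Step 15
Reactants: 25 C40 allylic bromide; 26 1-propynylmagnesium bromide (CH3C≡CMgBr)
Product: 27 (5E,10S,14R,18R,21E,25E,29E)-6,10,14,18,22,26,30,34-octamethylpentatriaconta-5,21,25,29-tetraen-2-yne
Conditions: CuCl (10 mol%), THF, 0 → 50 °C
Reagents that add atoms: 1-propynylmagnesium bromide (26), CC#C[Mg]Br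
Why: CuCl‑catalysed alkynyl Grignard–allyl bromide coupling should displace bromide at the primary allylic carbon and give the skipped enyne with the E‑C2′=C3′ olefin intact.

Step 16
Reactants: 28 chromium hexacarbonyl Cr(CO)6; 29 phenyllithium (PhLi); 30 trimethyloxonium tetrafluoroborate (Me3OBF4)
Product: 32 pentacarbonyl[methoxy(phenyl)methylidene]chromium (CO)5Cr=C(OMe)Ph, via lithium acylchromate 31 (not isolated)
Conditions: PhLi, Et2O, 0 → 23 °C; then Me3OBF4, CH2Cl2–H2O, 0 °C
Reagents that add atoms: phenyllithium (29), [Li]c1ccccc1; trimethyloxonium tetrafluoroborate (30), C[O+](C)C.F[B-](F)(F)F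
Why: Fischer carbene synthesis: PhLi adds to a CO ligand to give the acyl chromate, which the hard oxonium salt methylates on oxygen.

Step 17
Reactants: 32 carbene complex; 27 side‑chain 2‑alkyne
Product: 34 4-methoxy-3-methyl-2-[(2E,7S,11R,15R,18E,22E,26E)-3,7,11,15,19,23,27,31-octamethyldotriaconta-2,18,22,26-tetraen-1-yl]naphthalen-1-ol, via tricarbonylchromium naphthol complex 33 (not isolated)
Conditions: 32 (1.3 equiv), t-BuOMe (degassed), 55 °C, Ar; then air, MeCN, 23 °C
Reagents that add atoms: none
Why: Thermal loss of one CO from 32 lets the alkyne of 27 coordinate and insert into the Cr=C bond to give a vinylcarbene, CO insertion gives a chromium‑bound vinylketene, and its ketene carbon closes onto the phenyl ortho carbon before tautomerisation to the naphthol, which stays η6‑bound to Cr(CO)3 (33) until air releases it. This is the Dötz benzannulation of an aryl(alkoxy)carbene complex with an internal dialkyl alkyne, the reaction class known for 2‑methyl‑3‑prenyl naphthoquinone precursors. The single new ring, the six‑membered oxygenated ring, is closed by 6π‑electrocyclisation of the dienylketene, the new bonds being C1–C2 (carbene carbon to the methyl‑bearing alkyne carbon), C3–C4 (chain‑bearing alkyne carbon to CO) and C4–C4a (CO carbon to the aryl ortho carbon) in quinone numbering. No stereocentre is formed, and the three methyl‑bearing centres and four E olefins are remote from the reacting atoms and see only neutral conditions, so no allyl cation and no E/Z leakage can arise. The step needs chemoselectivity for the alkyne over the four trisubstituted olefins, which the carbene complex should provide because it does not engage unactivated trisubstituted alkenes at this temperature and the 1,4‑enyne geometry disfavours intramolecular cyclopropanation. Alkyne regiochemistry need not be controlled: 34 is the orientation expected to predominate (larger alkyne substituent next to the hydroxyl), and any material with methyl and chain exchanged is left in, because the oxidation of step 18 turns either orientation into the same quinone.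

Step 18
Reactants: 34 methoxynaphthol
Product: 35 2-methyl-3-[(2E,7S,11R,15R,18E,22E,26E)-3,7,11,15,19,23,27,31-octamethyldotriaconta-2,18,22,26-tetraen-1-yl]naphthalene-1,4-dione (CNP0293208.1)
Conditions: (NH4)2Ce(NO3)6 (2.5 equiv), MeCN–H2O (4:1), 0 °C, short reaction time
Reagents that add atoms: water, O
Why: Two‑electron oxidative demethylation of a 4‑methoxy‑1‑naphthol by (NH4)2Ce(NO3)6: water adds to the methoxy‑bearing ring carbon and methanol is lost, so the methyl/chain orientation set in step 17 no longer matters, and the brief cold oxidation should leave the isolated olefins untouched.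

**Compound list**

1 | (2E,6E)-farnesol | CC(C)=CCC/C(C)=C/CC/C(C)=C/CO | starting material
2 | tert-butyl(chloro)diphenylsilane | CC(C)(C)[Si](Cl)(c1ccccc1)c1ccccc1 | starting material
3 | tert-butyl(diphenyl){[(2E,6E)-3,7,11-trimethyldodeca-2,6,10-trien-1-yl]oxy}silane | CC(C)=CCC/C(C)=C/CC/C(C)=C/CO[Si](c1ccccc1)(c1ccccc1)C(C)(C)C | intermediate
4 | (2E,6E,10E)-12-[(tert-butyldiphenylsilyl)oxy]-2,6,10-trimethyldodeca-2,6,10-trien-1-ol | OC/C(C)=C/CC/C(C)=C/CC/C(C)=C/CO[Si](c1ccccc1)(c1ccccc1)C(C)(C)C | intermediate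
5 | (2R,6R,10S)-12-[(tert-butyldiphenylsilyl)oxy]-2,6,10-trimethyldodecan-1-ol | CC(C)(C)[Si](c1ccccc1)(c1ccccc1)OCC[C@@H](C)CCC[C@@H](C)CCC[C@@H](C)CO | intermediate
6 | {[(3S,7R,11R)-12-bromo-3,7,11-trimethyldodecyl]oxy}(tert-butyl)diphenylsilane | CC(C)(C)[Si](c1ccccc1)(c1ccccc1)OCC[C@@H](C)CCC[C@@H](C)CCC[C@@H](C)CBr | intermediate
7 | {[(2E,6E,10E)-12-bromo-3,7,11-trimethyldodeca-2,6,10-trien-1-yl]oxy}(tert-butyl)diphenylsilane | BrC/C(C)=C/CC/C(C)=C/CC/C(C)=C/CO[Si](c1ccccc1)(c1ccccc1)C(C)(C)C | intermediate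
8 | isopentylmagnesium bromide (3-methylbutylmagnesium bromide) | CC(C)CC[Mg]Br | starting material
9 | tert-butyl(diphenyl){[(2E,6E,10E)-3,7,11,15-tetramethylhexadeca-2,6,10-trien-1-yl]oxy}silane | CC(C)CCC/C(C)=C/CC/C(C)=C/CC/C(C)=C/CO[Si](c1ccccc1)(c1ccccc1)C(C)(C)C | intermediate
10 | (2E,6E,10E)-3,7,11,15-tetramethylhexadeca-2,6,10-trien-1-ol | CC(C)CCC/C(C)=C/CC/C(C)=C/CC/C(C)=C/CO | intermediate
11 | (2E,6E,10E)-1-chloro-3,7,11,15-tetramethylhexadeca-2,6,10-triene | CC(C)CCC/C(C)=C/CC/C(C)=C/CC/C(C)=C/CCl | intermediate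
12 | {(2R,6R,10S)-12-[(tert-butyldiphenylsilyl)oxy]-2,6,10-trimethyldodecyl}magnesium bromide | CC(C)(C)[Si](c1ccccc1)(c1ccccc1)OCC[C@@H](C)CCC[C@@H](C)CCC[C@@H](C)C[Mg]Br | intermediate
13 | tert-butyl(diphenyl){[(3S,7S,11R,14E,18E,22E)-3,7,11,15,19,23,27-heptamethyloctacosa-14,18,22-trien-1-yl]oxy}silane | CC(C)(C)[Si](c1ccccc1)(c1ccccc1)OCC[C@@H](C)CCC[C@@H](C)CCC[C@@H](C)CC/C=C(\C)CC/C=C(\C)CC/C=C(\C)CCCC(C)C | intermediate
14 | (3S,7S,11R,14E,18E,22E)-3,7,11,15,19,23,27-heptamethyloctacosa-14,18,22-trien-1-ol | OCC[C@@H](C)CCC[C@@H](C)CCC[C@@H](C)CC/C=C(\C)CC/C=C(\C)CC/C=C(\C)CCCC(C)C | intermediate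
15 | (6E,10E,14E,18R,22S,26S)-28-iodo-2,6,10,14,18,22,26-heptamethyloctacosa-6,10,14-triene | ICC[C@@H](C)CCC[C@@H](C)CCC[C@@H](C)CC/C=C(\C)CC/C=C(\C)CC/C=C(\C)CCCC(C)C | intermediate
16 | 1-(trimethylsilyl)propyne | CC#C[Si](C)(C)C | starting material
17 | 3-lithio-1-(trimethylsilyl)propyne | [Li]CC#C[Si](C)(C)C | intermediate
18 | trimethyl[(6S,10R,14R,17E,21E,25E)-6,10,14,18,22,26,30-heptamethylhentriaconta-17,21,25-trien-1-yn-1-yl]silane | C[Si](C)(C)C#CCCC[C@@H](C)CCC[C@@H](C)CCC[C@@H](C)CC/C=C(\C)CC/C=C(\C)CC/C=C(\C)CCCC(C)C | intermediate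
19 | (6S,10R,14R,17E,21E,25E)-6,10,14,18,22,26,30-heptamethylhentriaconta-17,21,25-trien-1-yne | C#CCCC[C@@H](C)CCC[C@@H](C)CCC[C@@H](C)CC/C=C(\C)CC/C=C(\C)CC/C=C(\C)CCCC(C)C | intermediate
20 | trimethylaluminium | C[Al](C)C | starting material
21 | paraformaldehyde (formaldehyde source) | C=O | starting material
22 | dimethyl[(1E,6S,10R,14R,17E,21E,25E)-2,6,10,14,18,22,26,30-octamethylhentriaconta-1,17,21,25-tetraen-1-yl]alumane | C[Al](C)/C=C(\C)CCC[C@@H](C)CCC[C@@H](C)CCC[C@@H](C)CC/C=C(\C)CC/C=C(\C)CC/C=C(\C)CCCC(C)C | intermediate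
23 | lithium butyl(dimethyl)[(1E,6S,10R,14R,17E,21E,25E)-2,6,10,14,18,22,26,30-octamethylhentriaconta-1,17,21,25-tetraen-1-yl]aluminate | [Li+].CCCC[Al-](C)(C)/C=C(\C)CCC[C@@H](C)CCC[C@@H](C)CCC[C@@H](C)CC/C=C(\C)CC/C=C(\C)CC/C=C(\C)CCCC(C)C | intermediate
24 | (2E,7S,11R,15R,18E,22E,26E)-3,7,11,15,19,23,27,31-octamethyldotriaconta-2,18,22,26-tetraen-1-ol | OC/C=C(\C)CCC[C@@H](C)CCC[C@@H](C)CCC[C@@H](C)CC/C=C(\C)CC/C=C(\C)CC/C=C(\C)CCCC(C)C | intermediate
25 | (2E,7S,11R,15R,18E,22E,26E)-1-bromo-3,7,11,15,19,23,27,31-octamethyldotriaconta-2,18,22,26-tetraene | BrC/C=C(\C)CCC[C@@H](C)CCC[C@@H](C)CCC[C@@H](C)CC/C=C(\C)CC/C=C(\C)CC/C=C(\C)CCCC(C)C | intermediate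
26 | 1-propynylmagnesium bromide | CC#C[Mg]Br | starting material
27 | (5E,10S,14R,18R,21E,25E,29E)-6,10,14,18,22,26,30,34-octamethylpentatriaconta-5,21,25,29-tetraen-2-yne | CC#CC/C=C(\C)CCC[C@@H](C)CCC[C@@H](C)CCC[C@@H](C)CC/C=C(\C)CC/C=C(\C)CC/C=C(\C)CCCC(C)C | intermediate
28 | chromium hexacarbonyl | O=C=[Cr](=C=O)(=C=O)(=C=O)(=C=O)=C=O | starting material
29 | phenyllithium | [Li]c1ccccc1 | starting material
30 | trimethyloxonium tetrafluoroborate | C[O+](C)C.F[B-](F)(F)F | starting material
31 | lithium pentacarbonyl[oxido(phenyl)methylidene]chromate | [Li+].[O-]C(=[Cr](=C=O)(=C=O)(=C=O)(=C=O)=C=O)c1ccccc1 | intermediate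
32 | pentacarbonyl[methoxy(phenyl)methylidene]chromium | COC(=[Cr](=C=O)(=C=O)(=C=O)(=C=O)=C=O)c1ccccc1 | intermediate
33 | tricarbonylchromium η6-complex of methoxynaphthol 34, metal bound to the newly formed oxygenated ring | COc1c(C)c(C/C=C(\C)CCC[C@@H](C)CCC[C@@H](C)CCC[C@@H](C)CC/C=C(\C)CC/C=C(\C)CC/C=C(\C)CCCC(C)C)c(O)c2ccccc12.O=C=[Cr](=C=O)=C=O | intermediate
34 | 4-methoxy-3-methyl-2-[(2E,7S,11R,15R,18E,22E,26E)-3,7,11,15,19,23,27,31-octamethyldotriaconta-2,18,22,26-tetraen-1-yl]naphthalen-1-ol | COc1c(C)c(C/C=C(\C)CCC[C@@H](C)CCC[C@@H](C)CCC[C@@H](C)CC/C=C(\C)CC/C=C(\C)CC/C=C(\C)CCCC(C)C)c(O)c2ccccc12 | intermediate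
35 | 2-methyl-3-[(2E,7S,11R,15R,18E,22E,26E)-3,7,11,15,19,23,27,31-octamethyldotriaconta-2,18,22,26-tetraen-1-yl]naphthalene-1,4-dione | CC1=C(C/C=C(\C)CCC[C@@H](C)CCC[C@@H](C)CCC[C@@H](C)CC/C=C(\C)CC/C=C(\C)CC/C=C(\C)CCCC(C)C)C(=O)c2ccccc2C1=O | target

**Step count**

Total steps: 18. Longest linear sequence: 15 (steps 1, 2, 5, 6, 7, 8, 9, 10, 11, 12, 13, 14, 15, 17, 18).

**Steps most likely to fail**

Step 3. The catalyst may discriminate the faces of the three olefins unequally, since two of them carry an allylic oxygen and one is purely alkyl‑substituted. Allylic C–O hydrogenolysis or olefin migration before reduction is also possible. Either would give a stereoisomer mixture that cannot be separated at any later stage. The fallback takes every stereocentre from the chiral pool and replaces steps 3, 4 and 9; it sets out from allylic chloride 11 and returns to the route at silyl ether 13. (R)-2-Methylbutane-1,4-diol F1 is monosilylated at the less hindered hydroxyl (TBDPSCl, imidazole, −20 °C, regioisomer removed by chromatography) to (R)-4-[(tert-butyldiphenylsilyl)oxy]-2-methylbutan-1-ol F2. Appel bromination gives (R)-(4-bromo-3-methylbutoxy)(tert-butyl)diphenylsilane F3, and Mg in THF gives the Grignard reagent F4. Li2CuCl4‑catalysed coupling of F4 with 11 gives the C25 silyl ether F5 (C15′ centre); Bu4NF gives the alcohol F6 and TsCl/pyridine the tosylate F7. A second Li2CuCl4‑catalysed coupling of F4 with F7 gives the silyl ether F8 (C11′ centre); desilylation gives the alcohol F9 and tosylation the tosylate F10. A third coupling of F4 with F10 (C7′ centre) gives 13, so that every stereocentre is bought and none is made.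

Step 9. The β‑branched Grignard reagent may attack the γ carbon (C19′) instead of C17′, the olefin geometry may leak through an allylcopper intermediate, or magnesium insertion may be incomplete and accompanied by Wurtz homocoupling. The fallback joins the same carbons by sulfone alkylation and desulfonylation; it sets out from chloride 11 and bromide 6 and returns at 13. Chloride 11 is displaced with PhSO2Na in DMF to give the allylic sulfone F11. Deprotonation with n-BuLi (THF–DMPU, −78 °C) gives the lithio sulfone F12, which is alkylated by 6 to give the sulfone F13 (epimers at the sulfonyl carbon, C17′). PdCl2(dppp)‑catalysed reduction with LiBHEt3 at 0 °C removes the sulfonyl group with retention of olefin position and E geometry to give 13.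

Step 17. The vinylketene intermediate may leak to cyclobutenone, indene or furan products, the carbene complex may decompose faster than it captures the lipophilic alkyne, or the naphthol may be lost during demetalation. The fallback builds the aryl–allyl bond instead and replaces steps 15 to 18; it sets out from allylic bromide 25 and returns at target 35. 1,4-Dimethoxy-2-methylnaphthalene F14 is brominated (Br2, CH2Cl2, 0 °C) to 2-bromo-1,4-dimethoxy-3-methylnaphthalene F15. Mg in THF gives the aryl Grignard reagent F16, which is coupled with 25 in the presence of CuBr·SMe2, a coupling known to retain allylic E geometry, to give 1,4-dimethoxy-2-methyl-3-(side chain)naphthalene F17. Oxidation with (NH4)2Ce(NO3)6 in MeCN–H2O gives 35.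

**Further compounds**

F1 | step 3 | (R)-2-methylbutane-1,4-diol | OCC[C@@H](C)CO
F2 | step 3 | (R)-4-[(tert-butyldiphenylsilyl)oxy]-2-methylbutan-1-ol | CC(C)(C)[Si](c1ccccc1)(c1ccccc1)OCC[C@@H](C)CO
F3 | step 3 | (R)-(4-bromo-3-methylbutoxy)(tert-butyl)diphenylsilane | CC(C)(C)[Si](c1ccccc1)(c1ccccc1)OCC[C@@H](C)CBr
F4 | step 3 | {(R)-4-[(tert-butyldiphenylsilyl)oxy]-2-methylbutyl}magnesium bromide | CC(C)(C)[Si](c1ccccc1)(c1ccccc1)OCC[C@@H](C)C[Mg]Br
F5 | step 3 | tert-butyl(diphenyl){[(3S,6E,10E,14E)-3,7,11,15,19-pentamethylicosa-6,10,14-trien-1-yl]oxy}silane | CC(C)(C)[Si](c1ccccc1)(c1ccccc1)OCC[C@@H](C)CC/C=C(\C)CC/C=C(\C)CC/C=C(\C)CCCC(C)C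
F6 | step 3 | (3S,6E,10E,14E)-3,7,11,15,19-pentamethylicosa-6,10,14-trien-1-ol | OCC[C@@H](C)CC/C=C(\C)CC/C=C(\C)CC/C=C(\C)CCCC(C)C
F7 | step 3 | (3S,6E,10E,14E)-3,7,11,15,19-pentamethylicosa-6,10,14-trien-1-yl 4-methylbenzenesulfonate | Cc1ccc(cc1)S(=O)(=O)OCC[C@@H](C)CC/C=C(\C)CC/C=C(\C)CC/C=C(\C)CCCC(C)C
F8 | step 3 | tert-butyl(diphenyl){[(3S,7R,10E,14E,18E)-3,7,11,15,19,23-hexamethyltetracosa-10,14,18-trien-1-yl]oxy}silane | CC(C)(C)[Si](c1ccccc1)(c1ccccc1)OCC[C@@H](C)CCC[C@@H](C)CC/C=C(\C)CC/C=C(\C)CC/C=C(\C)CCCC(C)C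
F9 | step 3 | (3S,7R,10E,14E,18E)-3,7,11,15,19,23-hexamethyltetracosa-10,14,18-trien-1-ol | OCC[C@@H](C)CCC[C@@H](C)CC/C=C(\C)CC/C=C(\C)CC/C=C(\C)CCCC(C)C
F10 | step 3 | (3S,7R,10E,14E,18E)-3,7,11,15,19,23-hexamethyltetracosa-10,14,18-trien-1-yl 4-methylbenzenesulfonate | Cc1ccc(cc1)S(=O)(=O)OCC[C@@H](C)CCC[C@@H](C)CC/C=C(\C)CC/C=C(\C)CC/C=C(\C)CCCC(C)C
F11 | step 9 | {[(2E,6E,10E)-3,7,11,15-tetramethylhexadeca-2,6,10-trien-1-yl]sulfonyl}benzene | CC(C)CCC/C(C)=C/CC/C(C)=C/CC/C(C)=C/CS(=O)(=O)c1ccccc1
F12 | step 9 | 1-lithio derivative of F11 (lithiated at the sulfonyl carbon) | CC(C)CCC/C(C)=C/CC/C(C)=C/CC/C(C)=C/C([Li])S(=O)(=O)c1ccccc1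
F13 | step 9 | tert-butyl(diphenyl){[(3S,7R,11R,14E,18E,22E)-3,7,11,15,19,23,27-heptamethyl-13-(phenylsulfonyl)octacosa-14,18,22-trien-1-yl]oxy}silane, both C13 epimers | CC(C)(C)[Si](c1ccccc1)(c1ccccc1)OCC[C@@H](C)CCC[C@@H](C)CCC[C@@H](C)CC(S(=O)(=O)c1ccccc1)/C=C(\C)CC/C=C(\C)CC/C=C(\C)CCCC(C)C
F14 | step 17 | 1,4-dimethoxy-2-methylnaphthalene | COc1cc(C)c(OC)c2ccccc12
F15 | step 17 | 2-bromo-1,4-dimethoxy-3-methylnaphthalene | COc1c(Br)c(C)c(OC)c2ccccc12
F16 | step 17 | (1,4-dimethoxy-3-methylnaphthalen-2-yl)magnesium bromide | COc1c([Mg]Br)c(C)c(OC)c2ccccc12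
F17 | step 17 | 1,4-dimethoxy-2-methyl-3-[(2E,7S,11R,15R,18E,22E,26E)-3,7,11,15,19,23,27,31-octamethyldotriaconta-2,18,22,26-tetraen-1-yl]naphthalene | COc1c(C)c(C/C=C(\C)CCC[C@@H](C)CCC[C@@H](C)CCC[C@@H](C)CC/C=C(\C)CC/C=C(\C)CC/C=C(\C)CCCC(C)C)c(OC)c2ccccc12
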